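The route rests on making ring B, the para-phenylene whose C1 carries the ether oxygen to ring A and whose C4 carries the CH2 of the bridge to ring C, with C2, C3, C5 and C6 as plain CH, from three alkynes. One [2+2+2] cycloaddition unites an aryl ethynyl ether, a but-3-ynyl terminus and acetylene; it forms ring B and, because the two alkynes sit at the ends of one chain, closes the 19-membered macrocycle in the same operation. The precursor is an open-chain tetramethyl ether with rings A, D and C already joined (A–CH2CH2–D–O–C), ring A bearing O–C≡CH and ring C bearing CH2CH2C≡CH. Demethylation finishes the synthesis.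

Key step: step 10

Remarks on the chemistry
- Ring letters: A and C are the two trioxygenated rings (A is bonded to ring B through oxygen, C through CH2CH2), B is the para-phenylene and D the meta-phenylene. The target has no stereocentre. The stilbene double bond made in step 3 is assumed to form as an E/Z mixture and is written without geometry until it is saturated in step 6.
- Design of the cyclisation precursor:
  - Both alkynes are left terminal, because a silyl cap would claim the metal-bound position and steer towards ortho fusion.
  - The phenols are carried as methyl ethers, which tolerate n-BuLi and the cationic rhodium catalyst.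
  - The sensitive ethynyl ether is released only in the last step before the cyclisation, from a stable dichlorovinyl ether.
  - The ring A hydroxyl is distinguished from the ring D hydroxyl by a benzyl group that is lost in the hydrogenation, so no separate deprotection is needed.
  - Acetylene is supplied dilute, not in excess, because each terminal alkyne could otherwise be capped by two acetylenes.

Step 1
Reactants: 1 3-hydroxy-4,5-dimethoxybenzaldehyde
Product: 2 3-(benzyloxy)-4,5-dimethoxybenzaldehyde
Conditions: BnBr, K2CO3, DMF, rt
Reagents that add atoms: benzyl bromide, BrCc1ccccc1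
Why: Williamson O-alkylation of the only phenol masks the ring A hydroxyl as a benzyl ether that the later hydrogenation removes without an extra step.

Step 2
Reactants: 3 3-hydroxybenzyl alcohol
Product: 4 (3-hydroxybenzyl)triphenylphosphonium bromide
Conditions: Ph3P·HBr, MeCN, reflux
Reagents that add atoms: triphenylphosphine hydrobromide, Br.c1ccc(cc1)P(c1ccccc1)c1ccccc1
Why: Acid-promoted substitution of the benzylic hydroxyl by triphenylphosphine gives the Wittig salt directly, the phenol being inert under these acidic conditions.

Step 3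
Reactants: 4 (3-hydroxybenzyl)triphenylphosphonium bromide; 2 3-(benzyloxy)-4,5-dimethoxybenzaldehyde
Product: 6 3-[2-(3-benzyloxy-4,5-dimethoxyphenyl)ethenyl]phenol (E/Z mixture), via phosphonium ylide phenoxide 5 (not isolated)
Conditions: KOtBu (2.3 equiv), THF, 0 °C to rt; then 1 M HCl
Reagents that add atoms: none
Why: Wittig olefination in which two equivalents of base give the phenoxide ylide, whose meta oxido group is not conjugated with the ylide carbon and so leaves its reactivity towards the aldehyde intact; the alkene geometry is irrelevant because the bond is saturated in step 6.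

Step 4
Reactants: 6 3-[2-(3-benzyloxy-4,5-dimethoxyphenyl)ethenyl]phenol; 7 3-bromo-4,5-dimethoxybenzaldehyde
Product: 8 3-{3-[2-(3-benzyloxy-4,5-dimethoxyphenyl)ethenyl]phenoxy}-4,5-dimethoxybenzaldehyde
Conditions: CuI (10 mol %), N,N-dimethylglycine·HCl (30 mol %), Cs2CO3, 1,4-dioxane, 100 °C
Reagents that add atoms: none
Why: Ligand-accelerated Ullmann diaryl ether synthesis with monovalent copper should couple the unhindered meta-substituted phenol with the ortho-methoxy aryl bromide, and the aldehyde has no α-hydrogen so it tolerates the carbonate base.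

Step 5
Reactants: 8 3-{3-[2-(3-benzyloxy-4,5-dimethoxyphenyl)ethenyl]phenoxy}-4,5-dimethoxybenzaldehyde
Product: 9 (2E)-3-(3-{3-[2-(3-benzyloxy-4,5-dimethoxyphenyl)ethenyl]phenoxy}-4,5-dimethoxyphenyl)prop-2-enal
Conditions: Ph3P=CHCHO (1.3 equiv), toluene, 90 °C
Reagents that add atoms: (triphenylphosphoranylidene)acetaldehyde, O=CC=P(c1ccccc1)(c1ccccc1)c1ccccc1
Why: Wittig reaction with the stabilised formyl ylide should give the E-enal and adds the two carbons that the butynyl chain of ring C still lacks.

Step 6
Reactants: 9 (2E)-3-(3-{3-[2-(3-benzyloxy-4,5-dimethoxyphenyl)ethenyl]phenoxy}-4,5-dimethoxyphenyl)prop-2-enal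
Product: 10 3-(3-{3-[2-(3-hydroxy-4,5-dimethoxyphenyl)ethyl]phenoxy}-4,5-dimethoxyphenyl)propanal
Conditions: H2 (1 atm), 10% Pd/C, EtOAc, rt, stopped after uptake of 3 equiv
Reagents that add atoms: none
Why: Heterogeneous catalytic hydrogenation should saturate the stilbene and enal C=C bonds and hydrogenolyse the benzyl ether in one operation, while a saturated aliphatic aldehyde is reduced much more slowly on Pd/C in a non-alcoholic solvent.

Step 7
Reactants: 10 3-(3-{3-[2-(3-hydroxy-4,5-dimethoxyphenyl)ethyl]phenoxy}-4,5-dimethoxyphenyl)propanal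
Product: 11 5-(2-{3-[5-(but-3-yn-1-yl)-2,3-dimethoxyphenoxy]phenyl}ethyl)-2,3-dimethoxyphenol
Conditions: Ohira–Bestmann reagent (1.5 equiv), K2CO3 (3 equiv), MeOH, 0 °C to rt
Reagents that add atoms: dimethyl (1-diazo-2-oxopropyl)phosphonate, COP(=O)(OC)C(=[N+]=[N-])C(C)=O
Why: Ohira–Bestmann (Seyferth–Gilbert) homologation, in which the diazomethylphosphonate anion formed by methanolysis converts the enolisable aldehyde into the terminal alkyne under mild carbonate conditions that only deprotonate the phenol reversibly.

Step 8
Reactants: 11 5-(2-{3-[5-(but-3-yn-1-yl)-2,3-dimethoxyphenoxy]phenyl}ethyl)-2,3-dimethoxyphenol; 12 trichloroethylene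
Product: 13 1-(but-3-yn-1-yl)-3-[3-(2-{3-[(E)-1,2-dichloroethenyloxy]-4,5-dimethoxyphenyl}ethyl)phenoxy]-4,5-dimethoxybenzene
Conditions: K2CO3 (2 equiv), trichloroethylene (2 equiv), DMF, 60 °C
Reagents that add atoms: none
Why: Base-mediated dichlorovinylation of a phenol, in which carbonate eliminates HCl from trichloroethylene and the phenoxide adds anti to the dichloroacetylene so formed to give the E-1,2-dichlorovinyl ether, the terminal alkyne being far too weakly acidic to take part.

Step 9
Reactants: 13 1-(but-3-yn-1-yl)-3-[3-(2-{3-[(E)-1,2-dichloroethenyloxy]-4,5-dimethoxyphenyl}ethyl)phenoxy]-4,5-dimethoxybenzene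
Product: 16 1-(but-3-yn-1-yl)-3-(3-{2-[3-(ethynyloxy)-4,5-dimethoxyphenyl]ethyl}phenoxy)-4,5-dimethoxybenzene, via chloroethynyl ether lithium acetylide 14 (not isolated), via dilithium diacetylide 15 (not isolated)
Conditions: n-BuLi (3.3 equiv), THF, −78 to −40 °C; then sat. aq. NH4Cl, −78 °C; rapid filtration through Et3N-deactivated silica, used at once
Reagents that add atoms: none
Why: Established ynol ether synthesis from dichlorovinyl ethers, in which n-BuLi first deprotonates the butynyl C–H, then eliminates HCl to the chloroethynyl ether and exchanges chlorine for lithium to give the lithium aryloxyacetylide, and protonation of the dilithium species returns both terminal alkynes.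

Step 10
Reactants: 16 1-(but-3-yn-1-yl)-3-(3-{2-[3-(ethynyloxy)-4,5-dimethoxyphenyl]ethyl}phenoxy)-4,5-dimethoxybenzene; 17 acetylene
Product: 18 macrocycle tetramethyl ether (the target with four OMe in place of the four OH)
Conditions: [Rh(cod)2]BF4 (20 mol %), rac-BINAP (20 mol %), pre-activated with H2 then purged with Ar; C2H2 (about 5 vol % in Ar, 1 atm), CH2Cl2, rt; 16 added by syringe pump over 16 h (final 1 mM)
Reagents that add atoms: none
Why: The cationic monovalent rhodium bisphosphine fragment binds the two terminal alkynes of 16 and couples them oxidatively through their unsubstituted CH carbons to a trivalent rhodacyclopentadiene that carries the aryloxy and the alkyl substituent on the two carbons bonded to rhodium; insertion of acetylene and reductive elimination then release the 1,4-disubstituted benzene and return the catalyst. The closest known reaction type is the cross-[2+2+2] cyclotrimerisation of long-chain terminal α,ω-diynes with a third alkyne at high dilution under cationic rhodium bisphosphine or CpCo catalysis, which gives para- and metacyclophanes, together with the rhodium-catalysed [2+2+2] cycloaddition of aryl ethynyl ethers to aryloxybenzenes. Ring B closes by cycloaddition through three new C–C bonds (C2–C3 between the former CH termini, C4–C5 and C6–C1 to the two acetylene carbons), and the 19-membered ring closes in paracyclophane mode as a consequence, because the preformed 15-atom tether then bridges C1 and C4 of the new arene without any bond of the tether being made. No stereocentre arises. The step needs 1,4- rather than 1,3- or 1,2-union of the two tethered alkynes, intramolecular rather than intermolecular diyne coupling, and uptake of exactly one acetylene: the first is backed by the preference of the larger substituents for the metal-bound carbons (the reason both alkynes are kept terminal) and by a tether long enough to span the para positions, the second by slow addition to about 1 mM, and the third by keeping acetylene dilute so that capping of each alkyne by two acetylenes does not outrun the intramolecular coupling.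

Step 11
Reactants: 18 macrocycle tetramethyl ether
Product: 20 target tetraphenol CNP0511668.0, via bis(bromodioxaborole) 19 (not isolated)
Conditions: BBr3 (8 equiv), CH2Cl2, −78 °C to rt; then ice-water, work-up under Ar
Reagents that add atoms: none
Why: Lewis-acid ether cleavage, in which BBr3 complexes each methoxy oxygen and bromide removes the methyl group by SN2 while the two diaryl ethers cannot be cleaved in this way, and hydrolysis of the cyclic borates on work-up frees the four phenols.

Compound list
1 | 3-hydroxy-4,5-dimethoxybenzaldehyde | COc1cc(C=O)cc(O)c1OC | starting material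
2 | 3-(benzyloxy)-4,5-dimethoxybenzaldehyde | COc1cc(C=O)cc(OCc2ccccc2)c1OC | intermediate
3 | 3-hydroxybenzyl alcohol | OCc1cccc(O)c1 | starting material
4 | (3-hydroxybenzyl)triphenylphosphonium bromide | [Br-].Oc1cccc(C[P+](c2ccccc2)(c2ccccc2)c2ccccc2)c1 | intermediate
5 | potassium 3-[(triphenylphosphoranylidene)methyl]phenolate (phosphonium ylide phenoxide, not isolated) | [K+].[O-]c1cccc(C=P(c2ccccc2)(c2ccccc2)c2ccccc2)c1 | intermediate
6 | 3-[2-(3-benzyloxy-4,5-dimethoxyphenyl)ethenyl]phenol (E/Z mixture) | COc1cc(C=Cc2cccc(O)c2)cc(OCc2ccccc2)c1OC | intermediate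
7 | 3-bromo-4,5-dimethoxybenzaldehyde | COc1cc(C=O)cc(Br)c1OC | starting material
8 | 3-{3-[2-(3-benzyloxy-4,5-dimethoxyphenyl)ethenyl]phenoxy}-4,5-dimethoxybenzaldehyde (E/Z mixture) | COc1cc(C=Cc2cccc(Oc3cc(C=O)cc(OC)c3OC)c2)cc(OCc2ccccc2)c1OC | intermediate
9 | (2E)-3-(3-{3-[2-(3-benzyloxy-4,5-dimethoxyphenyl)ethenyl]phenoxy}-4,5-dimethoxyphenyl)prop-2-enal (stilbene bond E/Z) | COc1cc(C=Cc2cccc(Oc3cc(/C=C/C=O)cc(OC)c3OC)c2)cc(OCc2ccccc2)c1OC | intermediate
10 | 3-(3-{3-[2-(3-hydroxy-4,5-dimethoxyphenyl)ethyl]phenoxy}-4,5-dimethoxyphenyl)propanal | COc1cc(CCc2cccc(Oc3cc(CCC=O)cc(OC)c3OC)c2)cc(O)c1OC | intermediate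
11 | 5-(2-{3-[5-(but-3-yn-1-yl)-2,3-dimethoxyphenoxy]phenyl}ethyl)-2,3-dimethoxyphenol | COc1cc(CCc2cccc(Oc3cc(CCC#C)cc(OC)c3OC)c2)cc(O)c1OC | intermediate
12 | trichloroethylene | ClC=C(Cl)Cl | starting material
13 | 1-(but-3-yn-1-yl)-3-[3-(2-{3-[(E)-1,2-dichloroethenyloxy]-4,5-dimethoxyphenyl}ethyl)phenoxy]-4,5-dimethoxybenzene | COc1cc(CCc2cccc(Oc3cc(CCC#C)cc(OC)c3OC)c2)cc(O/C(Cl)=C\Cl)c1OC | intermediate
14 | chloroethynyl ether lithium acetylide (ring A O–C≡C–Cl, ring C CH2CH2C≡CLi; not isolated) | COc1cc(CCc2cccc(Oc3cc(CCC#C[Li])cc(OC)c3OC)c2)cc(OC#CCl)c1OC | intermediate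
15 | dilithium diacetylide (ring A O–C≡CLi, ring C CH2CH2C≡CLi; not isolated) | [Li]C#COc1cc(CCc2cccc(c2)Oc2cc(CCC#C[Li])cc(OC)c2OC)cc(OC)c1OC | intermediate
16 | 1-(but-3-yn-1-yl)-3-(3-{2-[3-(ethynyloxy)-4,5-dimethoxyphenyl]ethyl}phenoxy)-4,5-dimethoxybenzene (acyclic diyne) | C#COc1cc(CCc2cccc(c2)Oc2cc(CCC#C)cc(OC)c2OC)cc(OC)c1OC | intermediate
17 | acetylene | C#C | starting material
18 | macrocycle tetramethyl ether (19-membered ring through rings A, B, C and D; OMe at the four positions that are OH in the target) | COc1cc2cc(c1OC)Oc1ccc(cc1)CCc1cc(OC)c(OC)c(c1)Oc1cccc(c1)CC2 | intermediate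
19 | bis(bromodioxaborole) of the macrocycle (each catechol unit of rings A and C bridged by B–Br; not isolated) | BrB1Oc2cc3cc(c2O1)Oc2ccc(cc2)CCc2cc4OB(Br)Oc4c(c2)Oc2cccc(c2)CC3 | intermediate
20 | CNP0511668.0, macrocyclic bis(bibenzyl) tetraphenol | Oc1cc2cc(c1O)Oc1ccc(cc1)CCc1cc(O)c(O)c(c1)Oc1cccc(c1)CC2 | target

Total step count: 11.
Longest linear sequence: 10 steps (steps 1 and 3 to 11, from 3-hydroxy-4,5-dimethoxybenzaldehyde); step 2 is a one-step side branch.

Steps most likely to fail

1. Step 10. Each terminal alkyne may be capped by two acetylenes before the two tethered alkynes meet on the metal. The alkynes may also join head-to-tail to give the meta-bridged isomer, or couple between molecules to give oligomers. The fallback uses a different ring closure; it sets out from 8 and returns at 18.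
   - Reduction of 8 with NaBH4 (MeOH, 0 °C) should give the benzylic alcohol {3-[3-(2-(3-benzyloxy-4,5-dimethoxyphenyl)ethenyl)phenoxy]-4,5-dimethoxyphenyl}methanol F1.
   - Hydrogenation (H2, Pd/C, EtOAc) should saturate the stilbene and remove the benzyl group to give the phenol alcohol 5-{2-[3-(5-(hydroxymethyl)-2,3-dimethoxyphenoxy)phenyl]ethyl}-2,3-dimethoxyphenol F2.
   - Nucleophilic aromatic substitution of its phenoxide on 4-fluorobenzaldehyde (K2CO3, DMF, 120 °C) should install ring B as the para-formylphenyl ether F3.
   - Ph3P·HBr (MeCN, reflux) should convert the benzylic alcohol into the phosphonium bromide F4.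
   - Slow addition of F4 to NaOMe in CH2Cl2 at high dilution should close the ring by intramolecular Wittig reaction to the macrocyclic stilbene F5 (E/Z mixture).
   - Hydrogenation (H2, Pd/C, EtOAc) of F5 then gives 18.

2. Step 9. The terminal aryl ethynyl ether may be lost by hydration or oligomerisation during aqueous work-up, concentration and chromatography. The fallback isolates a protected form; it sets out from 13 and returns at 16.
   - The dilithium diacetylide 15 is generated as before but quenched with Me3SiCl at −78 °C, giving the bis(trimethylsilyl) diyne F6, which should survive chromatography and storage.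
   - F6 is desilylated with Bu4NF (THF, −78 to 0 °C) immediately before the cyclisation, and the filtered solution of 16 is fed to step 10.

3. Step 5. The electron-rich aldehyde may react sluggishly, and the enal product may be homologated a second time by the formyl ylide. The fallback carries the new aldehyde in masked form; it sets out from 8 and returns at 10.
   - Wittig reaction of 8 with (1,3-dioxolan-2-ylmethyl)triphenylphosphonium bromide and KOtBu (THF, 0 °C to rt) should give the vinyl dioxolane F7 (E/Z mixture), which cannot react further with the ylide.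
   - Hydrogenation (H2, Pd/C, EtOAc) should saturate both double bonds and remove the benzyl group to give the saturated acetal phenol F8.
   - Aqueous HCl in THF at rt then releases the aldehyde 10.
   - This detour also keeps a free aldehyde out of the hydrogenation of step 6.

Further compounds
F1 | step 10 | {3-[3-(2-(3-benzyloxy-4,5-dimethoxyphenyl)ethenyl)phenoxy]-4,5-dimethoxyphenyl}methanol (E/Z mixture) | COc1cc(C=Cc2cccc(Oc3cc(CO)cc(OC)c3OC)c2)cc(OCc2ccccc2)c1OC
F2 | step 10 | 5-{2-[3-(5-(hydroxymethyl)-2,3-dimethoxyphenoxy)phenyl]ethyl}-2,3-dimethoxyphenol | COc1cc(CCc2cccc(Oc3cc(CO)cc(OC)c3OC)c2)cc(O)c1OC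
F3 | step 10 | 4-(5-{2-[3-(5-(hydroxymethyl)-2,3-dimethoxyphenoxy)phenyl]ethyl}-2,3-dimethoxyphenoxy)benzaldehyde | COc1cc(CCc2cccc(Oc3cc(CO)cc(OC)c3OC)c2)cc(Oc2ccc(C=O)cc2)c1OC
F4 | step 10 | [3-(3-{2-[3-(4-formylphenoxy)-4,5-dimethoxyphenyl]ethyl}phenoxy)-4,5-dimethoxybenzyl]triphenylphosphonium bromide | [Br-].COc1cc(CCc2cccc(Oc3cc(C[P+](c4ccccc4)(c4ccccc4)c4ccccc4)cc(OC)c3OC)c2)cc(Oc2ccc(C=O)cc2)c1OC
F5 | step 10 | macrocyclic stilbene tetramethyl ether (CH=CH between rings B and C, E/Z mixture) | COc1cc2cc(c1OC)Oc1ccc(cc1)C=Cc1cc(OC)c(OC)c(c1)Oc1cccc(c1)CC2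
F6 | step 9 | bis(trimethylsilyl) diyne (Me3Si caps on both alkyne termini of 16) | C[Si](C)(C)C#COc1cc(CCc2cccc(c2)Oc2cc(CCC#C[Si](C)(C)C)cc(OC)c2OC)cc(OC)c1OC
F7 | step 5 | 2-{2-[3-(3-(2-(3-benzyloxy-4,5-dimethoxyphenyl)ethenyl)phenoxy)-4,5-dimethoxyphenyl]ethenyl}-1,3-dioxolane (E/Z mixtures) | COc1cc(C=Cc2cccc(Oc3cc(C=CC4OCCO4)cc(OC)c3OC)c2)cc(OCc2ccccc2)c1OC
F8 | step 5 | 5-{2-[3-(5-(2-(1,3-dioxolan-2-yl)ethyl)-2,3-dimethoxyphenoxy)phenyl]ethyl}-2,3-dimethoxyphenol | COc1cc(CCc2cccc(Oc3cc(CCC4OCCO4)cc(OC)c3OC)c2)cc(O)c1OC
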